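The cyclopentenone ring C8–C12 (prostanoid numbering, C1 = ester carbon) is cut at both bonds to its ketone carbon C9. The feature used is that the only stereocentre, C12, lies between two sp2 ring neighbours, C11 and C8, which are bridged by that single carbonyl carbon. The ring therefore equals carbon monoxide plus a prochiral carbinol with two identical (Z)-2-iodovinyl arms. One palladium-catalysed carbonylative Heck cyclisation under a chiral bisphosphine should close the ring, fix C12 by choosing one arm, and leave a (Z)-iodomethylene at C7 for the α-chain. The precursor is the triethylsilyl ether of (1Z,4Z)-1,5-diiodo-3-[(Z)-oct-2-enyl]penta-1,4-dien-3-ol.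

Key step: step 7

Assumption: the hand of the ligand that leads to 12R cannot be derived in advance; BINAP is written and stands for whichever enantiomer of the best ligand gives 14.

Step 1
Reactants: 1 hexanal; 2 (2-carboxyethyl)triphenylphosphonium bromide
Product: 4 (Z)-non-3-enoic acid, via phosphonium ylide carboxylate 3 (not isolated)
Conditions: 2, NaN(SiMe3)2 (2.1 equiv), THF, 0 °C; then 1, −78 °C → rt; then 1 M HCl
Reagents that add atoms: none
Why: Wittig olefination of a non-stabilised ylide with an aliphatic aldehyde runs under kinetic control through the cis-oxaphosphetane and should give the (Z)-β,γ-unsaturated acid.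

Step 2
Reactants: 4 (Z)-non-3-enoic acid
Product: 5 methyl (Z)-non-3-enoate
Conditions: MeOH, H2SO4 (cat.), rt
Reagents that add atoms: methanol, CO
Why: Fischer esterification under mild acid catalysis should give the methyl ester without moving the β,γ double bond into conjugation.

Step 3
Reactants: 5 methyl (Z)-non-3-enoate; 6 ethynylmagnesium bromide
Product: 8 3-[(Z)-oct-2-enyl]penta-1,4-diyn-3-ol, via ethynyl ketone 7 (not isolated)
Conditions: 6 (3 equiv), LaCl3·2LiCl (0.3 equiv), THF, 0 °C; then aq. NH4Cl
Reagents that add atoms: none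
Why: Double Grignard addition to an ester, in which ynone 7 is more electrophilic than 5 and takes up the second acetylide, while the weakly basic acetylide and the oxophilic lanthanum salt should suppress enolisation of the C13 methylene.

Step 4
Reactants: 8 3-[(Z)-oct-2-enyl]penta-1,4-diyn-3-ol
Product: 9 triethyl{[3-[(Z)-oct-2-enyl]penta-1,4-diyn-3-yl]oxy}silane
Conditions: Et3SiOTf, 2,6-lutidine, CH2Cl2, −78 → 0 °C
Reagents that add atoms: triethylsilyl trifluoromethanesulfonate, CC[Si](CC)(CC)OS(=O)(=O)C(F)(F)F
Why: O-Silylation of a hindered tertiary propargylic alcohol with a silyl triflate and a hindered pyridine is standard, and the ether is needed later so that the oxygen can neither trap the acyl–palladium as a butenolide nor leave as a π-allyl nucleofuge.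

Step 5
Reactants: 9 triethyl{[3-[(Z)-oct-2-enyl]penta-1,4-diyn-3-yl]oxy}silane
Product: 11 triethyl{[1,5-diiodo-3-[(Z)-oct-2-enyl]penta-1,4-diyn-3-yl]oxy}silane, via mono-iodinated diyne 10 (not isolated)
Conditions: N-iodosuccinimide (2.4 equiv), AgNO3 (10 mol%), acetone, rt, dark
Reagents that add atoms: N-iodosuccinimide, O=C1CCC(=O)N1I
Why: Silver-catalysed electrophilic iodination of terminal alkynes goes through the silver acetylide and should leave the isolated (Z)-alkene and the silyl ether untouched.

Step 6
Reactants: 11 triethyl{[1,5-diiodo-3-[(Z)-oct-2-enyl]penta-1,4-diyn-3-yl]oxy}silane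
Product: 13 triethyl{[(1Z,4Z)-1,5-diiodo-3-[(Z)-oct-2-enyl]penta-1,4-dien-3-yl]oxy}silane, via half-reduced iodoenyne 12 (not isolated)
Conditions: 2-nitrobenzenesulfonohydrazide (5 equiv), Et3N, THF/i-PrOH, rt
Reagents that add atoms: none
Why: Diimide reduction, in which diimide released from the sulfonyl hydrazide delivers two hydrogens to one face of each iodoalkyne, should give both (Z)-iodoalkenes, the activated iodoalkynes being reduced faster than the 1,2-disubstituted C14=C15 alkene or the vinyl iodides formed.

Step 7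
Reactants: 13 triethyl{[(1Z,4Z)-1,5-diiodo-3-[(Z)-oct-2-enyl]penta-1,4-dien-3-yl]oxy}silane
Product: 14 (4R)-5-[(Z)-iodomethylidene]-4-[(Z)-oct-2-enyl]-4-(triethylsilyloxy)cyclopent-2-en-1-one
Conditions: Pd2(dba)3 (5 mol%), BINAP (12 mol%, whichever enantiomer gives 14), CO (5 atm), 1,2,2,6,6-pentamethylpiperidine (2 equiv), toluene, 60 °C
Reagents that add atoms: carbon monoxide, [C-]#[O+]
Why: Proposed new method: zerovalent palladium carrying the chiral bisphosphine should insert into the C–I bond of one arm (C10), take up CO to give the C9 acyl–palladium, which the Z geometry holds cis to C12, add syn across C8=C7 of the second arm and, after rotation about C8–C7, lose H8 by syn β-hydride elimination, which leaves iodine on C7 cis to the C9 carbonyl. The closest known reaction type is the carbonylative cyclisation (cyclic acylpalladation) of (Z)-1-iodo-1,4-dienes to 5-alkylidenecyclopent-2-enones, here extended to an iodoalkene as acceptor and joined to the enantiotopic-group selection known from desymmetrising Heck cyclisations. The cyclopentenone closes in the 5-exo-trig mode, which should beat 6-exo attack on C14=C15 and 6-endo attack at the iodine-bearing C7, while carbopalladation of the second arm before CO uptake would need a four-membered ring and the CO pressure keeps CO insertion ahead of direct Heck closure onto C14=C15. C12 is controlled by the ligand, because the irreversible oxidative addition picks one of the two mirror-related arms and the metalated arm becomes C10–C11, so the hand of the ligand fixes 12R. The step needs a single carbonylation and no O-acylation: the silyl ether blocks butenolide formation and ionisation at C12, and with a hindered amine as the only base and no nucleophile present, oxidative addition to the product β-iodoenone has no outlet and should revert. The Z,Z geometry of 13 secures both the cis placement needed for ring closure and the (Z)-iodomethylene.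

Step 8
Reactants: 15 methyl hex-5-ynoate
Product: 16 methyl (E)-6-(4,4,5,5-tetramethyl-1,3,2-dioxaborolan-2-yl)hex-5-enoate
Conditions: pinacolborane (1.2 equiv), dicyclohexylborane (10 mol%), neat, rt
Reagents that add atoms: pinacolborane, [H]B1OC(C)(C)C(C)(C)O1
Why: Borane-catalysed syn, anti-Markovnikov hydroboration of a terminal alkyne with pinacolborane should give the (E)-alkenylboronate and tolerate the ester.

Step 9
Reactants: 14 (4R)-5-[(Z)-iodomethylidene]-4-[(Z)-oct-2-enyl]-4-(triethylsilyloxy)cyclopent-2-en-1-one; 16 methyl (E)-6-(4,4,5,5-tetramethyl-1,3,2-dioxaborolan-2-yl)hex-5-enoate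
Product: 17 methyl (5E,7Z)-7-[(5R)-5-[(Z)-oct-2-enyl]-2-oxo-5-(triethylsilyloxy)cyclopent-3-en-1-ylidene]hept-5-enoate
Conditions: 16 (1.3 equiv), PdCl2(dppf) (5 mol%), K3PO4 (3 M aq., 3 equiv), THF, rt, degassed, dark
Reagents that add atoms: none
Why: Suzuki–Miyaura coupling of the activated β-iodoenone with the alkenylboronate runs at room temperature with retention at both sp2 carbons, so C6 should take the place of iodine cis to C9 (7Z) next to the 5E bond, and the silyl ether and ester tolerate the mild aqueous base.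

Step 10
Reactants: 17 methyl (5E,7Z)-7-[(5R)-5-[(Z)-oct-2-enyl]-2-oxo-5-(triethylsilyloxy)cyclopent-3-en-1-ylidene]hept-5-enoate
Product: 18 methyl (5E,7Z)-7-[2-[(Z)-oct-2-enyl]-4-oxo-2-(triethylsilyloxy)-6-oxabicyclo[3.1.0]hexan-3-ylidene]hept-5-enoate (10,11-epoxide, oxirane trans to the silyloxy group)
Conditions: 30% aq. H2O2 (3 equiv), NaOH (0.3 equiv), MeOH/THF, −30 → −10 °C
Reagents that add atoms: hydrogen peroxide, OO
Why: Weitz–Scheffer epoxidation, in which hydroperoxide should add to C11 of the strained endocyclic enone (the kinetic site for nucleophiles in cross-conjugated cyclopentenone prostanoids) faster than to the delocalised dienone arm and not at all to the isolated C14=C15 alkene; attack anti to the silyloxy group is expected, and both new centres are erased in step 11.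

Step 11
Reactants: 18 methyl (5E,7Z)-7-[2-[(Z)-oct-2-enyl]-4-oxo-2-(triethylsilyloxy)-6-oxabicyclo[3.1.0]hexan-3-ylidene]hept-5-enoate
Product: 21 methyl (5E,7Z)-7-[(5R)-3-bromo-5-hydroxy-5-[(Z)-oct-2-enyl]-2-oxocyclopent-3-en-1-ylidene]hept-5-enoate, via bromohydrin 19 (not isolated), via silyl bromoenone 20 (not isolated)
Conditions: 48% aq. HBr (3 equiv), MeCN, 0 °C → rt
Reagents that add atoms: hydrogen bromide, Br
Why: Acid opening of an α,β-epoxy ketone by bromide occurs at the α-carbon C10 with inversion, the β-hydroxy ketone 19 dehydrates through its enol to α-bromoenone 20, and the same aqueous acid hydrolyses the triethylsilyl ether, whose C12–O bond cannot ionise because the cation would be of the cyclopentadienone type.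

Step 12
Reactants: 21 methyl (5E,7Z)-7-[(5R)-3-bromo-5-hydroxy-5-[(Z)-oct-2-enyl]-2-oxocyclopent-3-en-1-ylidene]hept-5-enoate
Product: 22 methyl (5E,7Z)-7-[(5R)-5-acetoxy-3-bromo-5-[(Z)-oct-2-enyl]-2-oxocyclopent-3-en-1-ylidene]hept-5-enoate
Conditions: Ac2O (3 equiv), Sc(OTf)3 (5 mol%), MeCN, −20 °C
Reagents that add atoms: acetic anhydride, CC(=O)OC(C)=O
Why: Lewis-acid-catalysed acylation with acetic anhydride acetylates hindered tertiary alcohols at low temperature without a nucleophilic catalyst that could add reversibly to the dienone and scramble the 7Z bond, and C12 is not touched.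

Compound list
1 | hexanal | CCCCCC=O | starting material
2 | (2-carboxyethyl)triphenylphosphonium bromide | [Br-].OC(=O)CC[P+](c1ccccc1)(c1ccccc1)c1ccccc1 | starting material
3 | sodium 3-(triphenyl-λ5-phosphanylidene)propanoate (ylide) | [Na+].[O-]C(=O)CC=P(c1ccccc1)(c1ccccc1)c1ccccc1 | intermediate (not isolated)
4 | (Z)-non-3-enoic acid | CCCCC/C=C\CC(=O)O | intermediate
5 | methyl (Z)-non-3-enoate | CCCCC/C=C\CC(=O)OC | intermediate
6 | ethynylmagnesium bromide | C#C[Mg]Br | starting material
7 | (Z)-undec-5-en-1-yn-3-one | CCCCC/C=C\CC(=O)C#C | intermediate (not isolated)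
8 | 3-[(Z)-oct-2-enyl]penta-1,4-diyn-3-ol | CCCCC/C=C\CC(O)(C#C)C#C | intermediate
9 | triethyl{[3-[(Z)-oct-2-enyl]penta-1,4-diyn-3-yl]oxy}silane | CCCCC/C=C\CC(O[Si](CC)(CC)CC)(C#C)C#C | intermediate
10 | triethyl{[1-iodo-3-[(Z)-oct-2-enyl]penta-1,4-diyn-3-yl]oxy}silane (racemic) | CCCCC/C=C\CC(O[Si](CC)(CC)CC)(C#C)C#CI | intermediate (not isolated)
11 | triethyl{[1,5-diiodo-3-[(Z)-oct-2-enyl]penta-1,4-diyn-3-yl]oxy}silane | CCCCC/C=C\CC(O[Si](CC)(CC)CC)(C#CI)C#CI | intermediate
12 | triethyl{[(Z)-1,5-diiodo-3-[(Z)-oct-2-enyl]pent-1-en-4-yn-3-yl]oxy}silane (racemic) | CCCCC/C=C\CC(O[Si](CC)(CC)CC)(C#CI)/C=C\I | intermediate (not isolated)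
13 | triethyl{[(1Z,4Z)-1,5-diiodo-3-[(Z)-oct-2-enyl]penta-1,4-dien-3-yl]oxy}silane | CCCCC/C=C\CC(O[Si](CC)(CC)CC)(/C=C\I)/C=C\I | intermediate (key-step precursor)
14 | (4R)-5-[(Z)-iodomethylidene]-4-[(Z)-oct-2-enyl]-4-(triethylsilyloxy)cyclopent-2-en-1-one | CCCCC/C=C\C[C@@]1(O[Si](CC)(CC)CC)C=CC(=O)/C1=C\I | intermediate (key-step product)
15 | methyl hex-5-ynoate | COC(=O)CCCC#C | starting material
16 | methyl (E)-6-(4,4,5,5-tetramethyl-1,3,2-dioxaborolan-2-yl)hex-5-enoate | COC(=O)CCC/C=C/B1OC(C)(C)C(C)(C)O1 | intermediate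
17 | methyl (5E,7Z)-7-[(5R)-5-[(Z)-oct-2-enyl]-2-oxo-5-(triethylsilyloxy)cyclopent-3-en-1-ylidene]hept-5-enoate | CCCCC/C=C\C[C@@]1(O[Si](CC)(CC)CC)C=CC(=O)/C1=C\C=C\CCCC(=O)OC | intermediate
18 | methyl (5E,7Z)-7-[2-[(Z)-oct-2-enyl]-4-oxo-2-(triethylsilyloxy)-6-oxabicyclo[3.1.0]hexan-3-ylidene]hept-5-enoate, oxirane trans to the silyloxy group | CCCCC/C=C\C[C@@]1(O[Si](CC)(CC)CC)[C@H]2O[C@H]2C(=O)/C1=C\C=C\CCCC(=O)OC | intermediate
19 | methyl (5E,7Z)-7-[3-bromo-4-hydroxy-5-[(Z)-oct-2-enyl]-2-oxo-5-(triethylsilyloxy)cyclopentylidene]hept-5-enoate, Br trans to OH, OH trans to the silyloxy group | CCCCC/C=C\C[C@@]1(O[Si](CC)(CC)CC)[C@@H](O)[C@H](Br)C(=O)/C1=C\C=C\CCCC(=O)OC | intermediate (not isolated)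
20 | methyl (5E,7Z)-7-[(5R)-3-bromo-5-[(Z)-oct-2-enyl]-2-oxo-5-(triethylsilyloxy)cyclopent-3-en-1-ylidene]hept-5-enoate | CCCCC/C=C\C[C@@]1(O[Si](CC)(CC)CC)C=C(Br)C(=O)/C1=C\C=C\CCCC(=O)OC | intermediate (not isolated)
21 | methyl (5E,7Z)-7-[(5R)-3-bromo-5-hydroxy-5-[(Z)-oct-2-enyl]-2-oxocyclopent-3-en-1-ylidene]hept-5-enoate | CCCCC/C=C\C[C@@]1(O)C=C(Br)C(=O)/C1=C\C=C\CCCC(=O)OC | intermediate
22 | methyl (5E,7Z)-7-[(5R)-5-acetoxy-3-bromo-5-[(Z)-oct-2-enyl]-2-oxocyclopent-3-en-1-ylidene]hept-5-enoate | CCCCC/C=C\C[C@@]1(OC(C)=O)C=C(Br)C(=O)/C1=C\C=C\CCCC(=O)OC | target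

Total step count: 12. Longest linear sequence: 11 steps (steps 1–7 and 9–12); step 8 is a one-step branch.

Steps most likely to fail

Step 7. The acyl–palladium may not insert into the iodine-bearing alkene: it may close 6-exo onto C14=C15 or 6-endo at C7, the vinyl–palladium may cyclise onto C14=C15 before CO uptake, or the α-iodoalkyl–palladium may lose iodide. The product iodide may also be consumed by a second carbonylation, and the ligand may discriminate poorly between the two arms. The fallback exchanges the order of coupling and ring closure and uses known reaction types only; it sets out from 13 and comes back at 17. Bis-iodide 13, taken in threefold excess and recovered, would be coupled once with boronate 16 (Pd(PPh3)4, aq. K3PO4, THF, rt). This should give the racemic mono-coupled iodide, methyl (5E,7Z,11Z)-9-[(Z)-2-iodoethenyl]-9-(triethylsilyloxy)heptadeca-5,7,11-trienoate F1. F1 is a (Z)-1-iodo-1,4-diene with a carbon-substituted acceptor alkene, the substrate class of the established cyclic acylpalladation. Pd(PPh3)4, CO and Et3N in MeCN/THF at 60 °C should close it by the same syn-insertion and syn-elimination course, with C6 ending cis to C9, to the racemic form of 17, F2. Preparative HPLC on a chiral stationary phase would separate F2 into 17, which goes on to step 10, and its (S)-enantiomer F3.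

Step 10. Hydroperoxide may add at C7 or C5 of the dienone arm instead of C11, the base may isomerise the 7Z bond by reversible conjugate addition, or the ester may be hydrolysed. The fallback brings bromine to C10 without peroxide or hydroxide; it sets out from 17 and comes back at 20. Iodine and pyridine in CH2Cl2 (Baylis–Hillman-type addition, iodination and elimination, which does not touch isolated alkenes) should give the 10-iodo enone, methyl (5E,7Z)-7-[(5R)-3-iodo-5-[(Z)-oct-2-enyl]-2-oxo-5-(triethylsilyloxy)cyclopent-3-en-1-ylidene]hept-5-enoate F4. Palladium-catalysed stannylation with Me3SnSnMe3 (PdCl2(MeCN)2, NMP, rt) would give the 10-trimethylstannyl enone, methyl (5E,7Z)-7-[(5R)-5-[(Z)-oct-2-enyl]-2-oxo-5-(triethylsilyloxy)-3-(trimethylstannyl)cyclopent-3-en-1-ylidene]hept-5-enoate F5. N-Bromosuccinimide in THF at −78 °C would then replace tin by bromine at the same carbon to give 20, which is desilylated under the acid conditions of the last stage of step 11 to 21.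

Step 11. Strong aqueous acid may erode the 7Z and 5E geometry through reversible conjugate addition of bromide before dehydration and desilylation are complete, or may leave a mixture of 19, 20 and 21. The fallback separates the three events under non-protic or buffered conditions; it sets out from 18 and comes back at 21. MgBr2·OEt2 in Et2O at −20 °C should open 18 to bromohydrin 19, which is carried on crude. MsCl and Et3N in CH2Cl2 at 0 °C would convert it through the 11-mesylate, methyl (5E,7Z)-7-[3-bromo-4-(methylsulfonyloxy)-5-[(Z)-oct-2-enyl]-2-oxo-5-(triethylsilyloxy)cyclopentylidene]hept-5-enoate F6, into 20 by E1cB elimination. HF·pyridine buffered with pyridine in THF at 0 °C would then remove the silyl group to give 21.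

Further compounds
F1 | step 7 | methyl (5E,7Z,11Z)-9-[(Z)-2-iodoethenyl]-9-(triethylsilyloxy)heptadeca-5,7,11-trienoate (racemic) | CCCCC/C=C\CC(O[Si](CC)(CC)CC)(/C=C\I)/C=C\C=C\CCCC(=O)OC
F2 | step 7 | racemic methyl (5E,7Z)-7-[5-[(Z)-oct-2-enyl]-2-oxo-5-(triethylsilyloxy)cyclopent-3-en-1-ylidene]hept-5-enoate | CCCCC/C=C\CC1(O[Si](CC)(CC)CC)C=CC(=O)/C1=C\C=C\CCCC(=O)OC
F3 | step 7 | methyl (5E,7Z)-7-[(5S)-5-[(Z)-oct-2-enyl]-2-oxo-5-(triethylsilyloxy)cyclopent-3-en-1-ylidene]hept-5-enoate | CCCCC/C=C\C[C@]1(O[Si](CC)(CC)CC)C=CC(=O)/C1=C\C=C\CCCC(=O)OC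
F4 | step 10 | methyl (5E,7Z)-7-[(5R)-3-iodo-5-[(Z)-oct-2-enyl]-2-oxo-5-(triethylsilyloxy)cyclopent-3-en-1-ylidene]hept-5-enoate | CCCCC/C=C\C[C@@]1(O[Si](CC)(CC)CC)C=C(I)C(=O)/C1=C\C=C\CCCC(=O)OC
F5 | step 10 | methyl (5E,7Z)-7-[(5R)-5-[(Z)-oct-2-enyl]-2-oxo-5-(triethylsilyloxy)-3-(trimethylstannyl)cyclopent-3-en-1-ylidene]hept-5-enoate | CCCCC/C=C\C[C@@]1(O[Si](CC)(CC)CC)C=C([Sn](C)(C)C)C(=O)/C1=C\C=C\CCCC(=O)OC
F6 | step 11 | methyl (5E,7Z)-7-[3-bromo-4-(methylsulfonyloxy)-5-[(Z)-oct-2-enyl]-2-oxo-5-(triethylsilyloxy)cyclopentylidene]hept-5-enoate, Br trans to the mesylate | CCCCC/C=C\C[C@@]1(O[Si](CC)(CC)CC)[C@@H](OS(C)(=O)=O)[C@H](Br)C(=O)/C1=C\C=C\CCCC(=O)OC
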